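**Plan**

- Ring numbering of the target: C1 (C=O), C2 (bears CH2CO2Me), C3 (=CH), C4 (CHOH), C5 (CH–geranylgeranyl), C6 (CH2); C1′ is the first chain carbon.
- Feature used: C1 and C4 are 1,4 across the six-membered ring, and the sp2 carbon C2 lies between C1 and C3. If C2 is taken out and C1 joined to C3, the γ-hydroxy-enone becomes a 3-oxygenated cyclopent-2-en-1-ol, the oxygen pattern of a cyclopentane-1,3-dione.
- Retrosynthetic cuts, in order: (i) C1–C2 and C2–C3 of the six-membered ring (C2 leaves with its acetate arm, via a bicyclo[3.1.0]hexan-1-ol); (ii) C3–C4 of the cyclopentane (Claisen acylation); (iii) C5–C1′ (enolate alkylation).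
- Forward: the chain is joined first (step 3), the five-membered ring closes (step 5), the three-membered ring is added on the enol ether C1=C3 (step 9), and the six-membered ring arises last by enlargement of the five-membered ring (step 10).
- Stereochemistry: C5 comes from an Evans alkylation with the (R)-benzyloxazolidinone. C4 comes from hydride attack anti to the chain on the C4 ketone, which gives the cis alcohol. Both centres are spectators afterwards.

Key step: step 10

Remark: the target is read as (4R,5R) with hydroxyl and chain cis; "geranylgeranyl" means the all-E (2E,6E,10E)-3,7,11,15-tetramethylhexadeca-2,6,10,14-tetraen-1-yl group. Both epimers at the cyclopropane carbon that carries the ester arm are carried on, since this carbon becomes sp2 in step 10.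

**Route**

Step 1
Reactants: 1 (2E,6E,10E)-geranylgeraniol
Product: 2 (2E,6E,10E)-geranylgeranyl bromide
Conditions: PBr3 (0.4 equiv), Et2O, −10 °C, dark; used crude
Reagents that add atoms: phosphorus tribromide, BrP(Br)Br
Why: Bromination of the primary allylic alcohol through its phosphite ester (SN2 by bromide) at low temperature should leave the 2E double bond in place and give no allylic transposition.

Step 2
Reactants: 3 (R)-4-benzyl-1,3-oxazolidin-2-one; 4 pent-4-enoyl chloride
Product: 5 (R)-4-benzyl-3-(pent-4-enoyl)-1,3-oxazolidin-2-one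
Conditions: n-BuLi, THF, −78 °C; then 4, −78 → 0 °C
Reagents that add atoms: none
Why: N-Acylation of the lithiated oxazolidinone by an acid chloride is the standard entry to an Evans imide.

Step 3
Reactants: 5 (R)-4-benzyl-3-(pent-4-enoyl)-1,3-oxazolidin-2-one; 2 geranylgeranyl bromide
Product: 6 (R)-4-benzyl-3-[(2S,4E,8E,12E)-5,9,13,17-tetramethyl-2-(prop-2-en-1-yl)octadeca-4,8,12,16-tetraenoyl]-1,3-oxazolidin-2-one
Conditions: NaN(SiMe3)2, THF, −78 °C; then 2, −78 → −40 °C
Reagents that add atoms: none
Why: Evans alkylation: the chelated Z-enolate is alkylated by the allylic bromide (SN2, no allylic shift) on the face opposite the benzyl group of the (R)-auxiliary, which sets the future C5 (2S in 6).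

Step 4
Reactants: 6 the alkylated imide
Product: 7 (R)-4-benzyl-3-[(2R,4E,8E,12E)-5,9,13,17-tetramethyl-2-(2-oxopropyl)octadeca-4,8,12,16-tetraenoyl]-1,3-oxazolidin-2-one
Conditions: PdCl2 (10 mol %), CuCl, O2 (1 atm), DMF/H2O 7:1, 23 °C
Reagents that add atoms: water, O (carbonyl oxygen); dioxygen, O=O (terminal oxidant)
Why: Tsuji–Wacker oxidation: divalent palladium activates only the monosubstituted alkene and water adds at its internal carbon to give the methyl ketone, while the trisubstituted chain alkenes, the imide and the stereocentre are untouched.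

Step 5
Reactants: 7 the keto imide
Product: 8 (R)-4-geranylgeranylcyclopentane-1,3-dione
Conditions: LiN(SiMe3)2 (1.2 equiv), THF, −78 → 0 °C; cold 1 M HCl; auxiliary 3 recovered
Reagents that add atoms: none
Why: Intramolecular Claisen (Dieckmann-type) acylation: the kinetic methyl-ketone enolate attacks the exocyclic imide carbonyl (5-exo-trig) and expels the auxiliary; the dione is held as its enolate and the α-branched imide resists enolisation, so the stereocentre should survive.

Step 6
Reactants: 8 (R)-4-geranylgeranylcyclopentane-1,3-dione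
Product: 9 (R)-5-geranylgeranyl-3-(triisopropylsilyloxy)cyclopent-2-en-1-one
Conditions: i-Pr3SiOTf (1.05 equiv), 2,6-lutidine, CH2Cl2, −78 °C
Reagents that add atoms: triisopropylsilyl trifluoromethanesulfonate, CC(C)[Si](OS(=O)(=O)C(F)(F)F)(C(C)C)C(C)C
Why: O-Silylation of the dione by the bulky silyl triflate should occur at the oxygen remote from the branched carbon, which is also the more stable vinylogous silyl ester (no A(1,2) strain); this places the enol ether at C1=C3 and leaves the C4 ketone next to the stereocentre.

Step 7
Reactants: 9 the vinylogous silyl ester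
Product: 10 (1R,5R)-5-geranylgeranyl-3-(triisopropylsilyloxy)cyclopent-2-en-1-ol (hydroxyl and chain cis)
Conditions: LiBH(s-Bu)3, THF, −78 °C; aq. NaHCO3; chromatography on Et3N-deactivated silica
Reagents that add atoms: none
Why: 1,2-Reduction of the vinylogous ester carbonyl by a bulky borohydride, which approaches anti to the adjacent chain and so sets the carbinol cis to it (the usual outcome for 2-alkylcyclopentanones); the β-siloxy group disfavours 1,4-attack.

Step 8
Reactants: 11 diiodomethane; 12 methyl bromoacetate
Product: 13 methyl 3,3-diiodopropanoate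
Conditions: NaN(SiMe3)2, THF/Et2O, −78 °C, dark; then 12, −78 °C; cold AcOH quench
Reagents that add atoms: none
Why: SN2 alkylation of NaCHI2 (from deprotonation of diiodomethane) by the activated primary bromide, the known route to 1,1-diiodoalkanes; low temperature and an acidic quench are meant to prevent E1cB loss of HI.

Step 9
Reactants: 10 the cis siloxy-cyclopentenol; 13 methyl 3,3-diiodopropanoate
Product: 14 methyl 2-[(3R,4R)-4-hydroxy-3-geranylgeranyl-1-(triisopropylsilyloxy)bicyclo[3.1.0]hexan-6-yl]acetate (cyclopropane cis to the hydroxyl; both C6 epimers)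
Conditions: Et2Zn (3 equiv), 13 (2.5 equiv), CH2Cl2, −40 → 0 °C; aq. NaHCO3
Reagents that add atoms: none
Why: Proposed new method: Et2Zn converts 10 into its O–ZnEt derivative and zinc–iodine exchange with 13 gives the carbenoid EtZnCH(I)CH2CO2Me, held in a five-membered chelate by its ester carbonyl; delivered from the zinc-bound oxygen it should add to the adjacent, strongly nucleophilic enol ether C1=C3 on the hydroxyl face through a butterfly-type transition state, faster than its own 1,2-hydride shift to methyl acrylate (slowed because the migrating hydrogens lie next to the ester) and faster than attack on the unactivated chain alkenes; the closest known reaction type is the hydroxyl-directed Simmons–Smith–Furukawa cyclopropanation of allylic alcohols with alkyl-substituted 1,1-diiodoalkanes, here with a β-ester on the carbenoid; the two ring-fusion centres are set cis to the hydroxyl by this delivery and, like the epimeric carbenoid carbon, are erased in step 10.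

Step 10
Reactants: 14 the ester-bearing siloxycyclopropane
Product: 17 methyl 2-[(3R,4R)-3-hydroxy-4-geranylgeranyl-6-oxocyclohex-1-en-1-yl]acetate (target), via bicyclic cyclopropanol 15 (not isolated), via ring-expanded 3-chloro ketone 16 (not isolated)
Conditions: Bu4NF/AcOH (1:1, 1.1 equiv), THF, −20 °C; then FeCl3 (3 equiv), pyridine, DMF, 0 °C; then NaOAc, MeOH, 40 °C
Reagents that add atoms: none
Why: Fluoride frees cyclopropanol 15, whose alkoxide on FeCl3 (trivalent iron) is oxidised by one electron to an alkoxy radical; β-scission of the bond shared by the two rings (C1–C3) makes C1 the ketone and leaves a secondary radical on C3 of the new six-membered ring, which takes chlorine from FeCl3 to give 16, and acetate then removes the acidic C2–H (E1cB) to place the double bond at C2=C3. The closest known reaction type is the Ito–Saegusa FeCl3 ring enlargement of bicyclic siloxycyclopropanes to 2-cycloalkenones, which has also been applied to carbenoid carbons bearing an alkyl group. No ring is closed: the six-membered ring arises by fragmentation of the fusion bond of the five- and three-membered rings, so the cyclopentane gains the carbenoid carbon as C2 together with its acetate arm. No stereocentre is formed; C4 and C5 are not α to the carbonyl and stay as set, and the three cyclopropane centres become sp2 or CH2. The step needs scission of the fusion bond and not of the bond to the ester-bearing carbon, and chlorine transfer faster than 5-exo capture of the C3 radical by the nearest chain alkene; the first should follow from the larger strain release and the ring-secondary radical, the second from excess FeCl3, and the elimination can only run toward C2.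

**Compound list**

1 | (2E,6E,10E)-geranylgeraniol | OC/C=C(\C)CC/C=C(\C)CC/C=C(\C)CCC=C(C)C | starting material
2 | (2E,6E,10E)-geranylgeranyl bromide | BrC/C=C(\C)CC/C=C(\C)CC/C=C(\C)CCC=C(C)C | intermediate
3 | (R)-4-benzyl-1,3-oxazolidin-2-one | O=C1N[C@H](Cc2ccccc2)CO1 | starting material
4 | pent-4-enoyl chloride | C=CCCC(Cl)=O | starting material
5 | (R)-4-benzyl-3-(pent-4-enoyl)-1,3-oxazolidin-2-one | C=CCCC(=O)N1[C@H](Cc2ccccc2)COC1=O | intermediate
6 | (R)-4-benzyl-3-[(2S,4E,8E,12E)-5,9,13,17-tetramethyl-2-(prop-2-en-1-yl)octadeca-4,8,12,16-tetraenoyl]-1,3-oxazolidin-2-one | C=CC[C@@H](C/C=C(\C)CC/C=C(\C)CC/C=C(\C)CCC=C(C)C)C(=O)N1[C@H](Cc2ccccc2)COC1=O | intermediate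
7 | (R)-4-benzyl-3-[(2R,4E,8E,12E)-5,9,13,17-tetramethyl-2-(2-oxopropyl)octadeca-4,8,12,16-tetraenoyl]-1,3-oxazolidin-2-one | CC(=O)C[C@@H](C/C=C(\C)CC/C=C(\C)CC/C=C(\C)CCC=C(C)C)C(=O)N1[C@H](Cc2ccccc2)COC1=O | intermediate
8 | (R)-4-geranylgeranylcyclopentane-1,3-dione | O=C1CC(=O)[C@H](C/C=C(\C)CC/C=C(\C)CC/C=C(\C)CCC=C(C)C)C1 | intermediate
9 | (R)-5-geranylgeranyl-3-(triisopropylsilyloxy)cyclopent-2-en-1-one | CC(C)[Si](OC1=CC(=O)[C@H](C/C=C(\C)CC/C=C(\C)CC/C=C(\C)CCC=C(C)C)C1)(C(C)C)C(C)C | intermediate
10 | (1R,5R)-5-geranylgeranyl-3-(triisopropylsilyloxy)cyclopent-2-en-1-ol | CC(C)[Si](OC1=C[C@H](O)[C@H](C/C=C(\C)CC/C=C(\C)CC/C=C(\C)CCC=C(C)C)C1)(C(C)C)C(C)C | intermediate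
11 | diiodomethane | ICI | starting material
12 | methyl bromoacetate | COC(=O)CBr | starting material
13 | methyl 3,3-diiodopropanoate | COC(=O)CC(I)I | intermediate
14 | methyl 2-[(3R,4R)-4-hydroxy-3-geranylgeranyl-1-(triisopropylsilyloxy)bicyclo[3.1.0]hexan-6-yl]acetate, cyclopropane cis to OH, C6 epimers | CC(C)[Si](C(C)C)(C(C)C)O[C@@]12[C@@H]([C@H](O)[C@H](C/C=C(\C)CC/C=C(\C)CC/C=C(\C)CCC=C(C)C)C1)C2CC(=O)OC | intermediate
15 | methyl 2-[(3R,4R)-1,4-dihydroxy-3-geranylgeranylbicyclo[3.1.0]hexan-6-yl]acetate | O[C@@]12[C@@H]([C@H](O)[C@H](C/C=C(\C)CC/C=C(\C)CC/C=C(\C)CCC=C(C)C)C1)C2CC(=O)OC | intermediate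
16 | methyl 2-[(3R,4R)-2-chloro-3-hydroxy-4-geranylgeranyl-6-oxocyclohexyl]acetate, epimers at C1 and C2 | COC(=O)CC1C(Cl)[C@H](O)[C@H](C/C=C(\C)CC/C=C(\C)CC/C=C(\C)CCC=C(C)C)CC1=O | intermediate
17 | methyl 2-[(3R,4R)-3-hydroxy-4-geranylgeranyl-6-oxocyclohex-1-en-1-yl]acetate | COC(=O)CC1=C[C@H](O)[C@H](C/C=C(\C)CC/C=C(\C)CC/C=C(\C)CCC=C(C)C)CC1=O | target

**Step count**

Total: 10 steps. Longest linear sequence: 8 steps (step 1 or 2, then 3, 4, 5, 6, 7, 9, 10).

**Steps most likely to fail**

1. Step 9 (Proposed new method). The ester-bearing zinc carbenoid may decompose by 1,2-hydride shift or by enolisation and loss of iodide before it is transferred, or it may react too slowly at the hindered enol ether and begin to attack the chain alkenes. The fallback uses known chemistry, sets out from 10 and returns at 17. Hydroxyl-directed Simmons–Smith–Furukawa cyclopropanation (Et2Zn, CH2I2, CH2Cl2, 0 °C) should give the unsubstituted siloxycyclopropane F1. The three operations of step 10 then lead through the cyclopropanol F2 and the chloro ketone F3 to the hydroxy enone F4. The hydroxyl is silylated (Et3SiCl, imidazole) to the triethylsilyl ether F5, so that the next step cannot end in iodoetherification with the nearest chain alkene. α-Iodination (I2, pyridine, CH2Cl2) should give the 2-iodo enone F6. Negishi coupling with the Reformatsky reagent BrZnCH2CO2Me (Pd(PPh3)4, THF) should give the protected target F7, and HF·pyridine then releases 17.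

2. Step 10 (key step). β-Scission may take place at the bond to the ester-bearing cyclopropane carbon instead of the fusion bond, the C3 radical may be captured by the C2′=C3′ alkene before chlorine transfer, or cyclopropanol 15 may lactonise onto the ester before it is oxidised. The fallback replaces the radical fragmentation by a polar ring enlargement; it sets out from 10 and returns at 17. Iodocyclopropanation with the zinc carbenoid from CHI3 and Et2Zn should give the iodocyclopropane F8. On warming with 2,6-lutidine in MeCN this should lose iodide with cyclopropyl-to-allyl opening assisted by the siloxy group, and after loss of the silyl group give the hydroxy enone F4. From there the route of the first fallback is followed through the silyl ether F5, the iodo enone F6 and the protected target F7 to 17.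

3. Step 6. Silylation may occur on the more hindered oxygen and give the regioisomeric enol ether, or a second silylation may enolise the ketone toward C5 and erode its configuration. The fallback fixes the position of the enol ether by construction; it sets out from 2 and returns at 9. Commercial cyclopentane-1,3-dione is silylated (i-Pr3SiOTf, 2,6-lutidine) to the parent vinylogous silyl ester F9. Stork–Danheiser alkylation (LiN(i-Pr)2, THF, −78 °C, then 2) at the α′ carbon should give the racemic vinylogous silyl ester F10. Preparative chromatography on a chiral stationary phase then supplies 9, and the unwanted enantiomer can be racemised by deprotonation and reprotonation and recycled.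

**Further compounds**

F1 | step 9 | (2R,3R)-3-geranylgeranyl-5-(triisopropylsilyloxy)bicyclo[3.1.0]hexan-2-ol, cyclopropane cis to OH | CC(C)[Si](C(C)C)(C(C)C)O[C@@]12[C@@H]([C@H](O)[C@H](C/C=C(\C)CC/C=C(\C)CC/C=C(\C)CCC=C(C)C)C1)C2
F2 | step 9 | (3R,4R)-3-geranylgeranylbicyclo[3.1.0]hexane-1,4-diol | O[C@@]12[C@@H]([C@H](O)[C@H](C/C=C(\C)CC/C=C(\C)CC/C=C(\C)CCC=C(C)C)C1)C2
F3 | step 9 | (4R,5R)-3-chloro-4-hydroxy-5-geranylgeranylcyclohexan-1-one | O=C1CC(Cl)[C@H](O)[C@H](C/C=C(\C)CC/C=C(\C)CC/C=C(\C)CCC=C(C)C)C1
F4 | step 9 | (4R,5R)-4-hydroxy-5-geranylgeranylcyclohex-2-en-1-one | O=C1C=C[C@H](O)[C@H](C/C=C(\C)CC/C=C(\C)CC/C=C(\C)CCC=C(C)C)C1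
F5 | step 9 | (4R,5R)-5-geranylgeranyl-4-(triethylsilyloxy)cyclohex-2-en-1-one | O=C1C=C[C@H](O[Si](CC)(CC)CC)[C@H](C/C=C(\C)CC/C=C(\C)CC/C=C(\C)CCC=C(C)C)C1
F6 | step 9 | (4R,5R)-5-geranylgeranyl-2-iodo-4-(triethylsilyloxy)cyclohex-2-en-1-one | O=C1C(I)=C[C@H](O[Si](CC)(CC)CC)[C@H](C/C=C(\C)CC/C=C(\C)CC/C=C(\C)CCC=C(C)C)C1
F7 | step 9 | methyl 2-[(3R,4R)-4-geranylgeranyl-6-oxo-3-(triethylsilyloxy)cyclohex-1-en-1-yl]acetate | COC(=O)CC1=C[C@H](O[Si](CC)(CC)CC)[C@H](C/C=C(\C)CC/C=C(\C)CC/C=C(\C)CCC=C(C)C)CC1=O
F8 | step 10 | (2R,3R)-3-geranylgeranyl-6-iodo-5-(triisopropylsilyloxy)bicyclo[3.1.0]hexan-2-ol | CC(C)[Si](C(C)C)(C(C)C)O[C@@]12[C@@H]([C@H](O)[C@H](C/C=C(\C)CC/C=C(\C)CC/C=C(\C)CCC=C(C)C)C1)C2I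
F9 | step 6 | 3-(triisopropylsilyloxy)cyclopent-2-en-1-one | CC(C)[Si](C(C)C)(C(C)C)OC1=CC(=O)CC1
F10 | step 6 | rac-5-geranylgeranyl-3-(triisopropylsilyloxy)cyclopent-2-en-1-one | CC(C)[Si](OC1=CC(=O)C(C/C=C(\C)CC/C=C(\C)CC/C=C(\C)CCC=C(C)C)C1)(C(C)C)C(C)C
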